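The numbers in the tables are calculated with made-up constants, noise included.

Percent of the charge is what holds still here: at 3.00 h the autumn run, charged with 0.046 M, shows 20.2% target, and the spring run, charged with 0.10 M, shows 20.4%. Both have the same catalyst, so I treat the runs as pseudo-first-order in substrate and reckon the flask in percent.

| setting | autumn | spring | flask |
|---|---|---|---|
| substrate | 0.046 M | 0.10 M | 0.069 M |
| catalyst | 8.3 mM | 8.3 mM | 8.3 mM |
| remark | run made earlier | run made earlier |  |
| time |  |  | 8.0 h |

- autumn (time / h: target / %, substrate / %): 0.500: 11.0, 4.5; 1.33: 14.1, 4.3; 3.00: 20.2, 2.7; 6.00: 24.9, 2.2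
- spring (time / h: target / %, substrate / %): 1.50: 15.4, 4.0; 3.00: 20.4, 3.4; 5.00: 24.8, 2.4; 6.00: 25.4, 2.1

(standard deviation of a reading: 0.5 percentage points)

- the analysis behind the earlier runs scatters by 0.5 percentage points, standard deviation

- concentration of target at 8.0 h, in M
- concentration of substrate at 8.0 h, in M
- concentration of isomer of the product A at 8.0 h, in M

The readings make a ladder. On the fastest rung, autumn substrate is down to 4.5% by 0.500 h, a time much shorter than the 8.0 h asked. On the next rung, over hours, target gains 0.0350 h⁻¹ of the charge up to 3.00 h, then 0.0162 h⁻¹, about half. On the slowest rung, the target-per-substrate ratio, [target]/[substrate] at the last readings of both runs, reads 11.7, though substrate near 2.1% carries a scatter of 0.5 percentage points.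

My first pass keeps the last gain and puts target at 28.4%. Going round again, I let the gain fall once more by the factor 0.462, which gives 26.6%, so [target] is 0.0184 M and, dividing by the ratio, [substrate] is 0.00157 M. The isomer of the product A was never read, so the remainder, 0.0490 M, is a ceiling for it, not a value.

The forecast also reckons in percent, but it takes the isomer of the product A as the remainder itself, “assuming a closed balance”, and it gives 0.0192 M target, 0.0012 M substrate and 0.0486 M isomer of the product A.

The flask gives 0.0178 M target, 0.00157 M substrate and 0.0268 M isomer of the product A, and it also holds 32.3% uncatalysed product at 8.00 h.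

    substrate + catalyst ⇌ target + catalyst, rate k1*[substrate]*[catalyst] forward; the back reaction follows from the equilibrium constant (K = 12.0, k = 0.0537 M⁻¹ s⁻¹)
    substrate + catalyst ⇌ isomer of the product A + catalyst, rate k2*[substrate]*[catalyst] forward; the back reaction follows from the equilibrium constant (K = 15.9, k = 0.485 M⁻¹ s⁻¹)
    substrate + catalyst ⇌ isomer of the product B + catalyst, rate k3*[substrate]*[catalyst] forward; the back reaction follows from the equilibrium constant (K = 0.328, k = 0.0191 M⁻¹ s⁻¹)
    substrate → uncatalysed product (k = 3.00 × 10⁻⁴ s⁻¹)

The flask's ratio is 11.3, against the 11.7 read earlier. A neighbouring flask charged with 0.28 M holds 0.0724 M target at the same time, which the ratio turns into 0.00619 M substrate, and that flask holds 0.00636 M.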